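## Structural features

Labdane numbering is used for atoms throughout (decalin C1–C10, side chain C11–C16, C17 on C8, C20 on C10); compound names use naphthalene numbering. Rings A and B form a trans-decalin fused at C5–C10; ring A is a bare cyclohexane whose gem-dimethyl carbon C4 flanks C5 and whose C1 flanks the quaternary, methyl-bearing C10. Ring B carries all the functionality: an axial 6β-acetate, a pseudoaxial allylic 7α-hydroxyl, and a tetrasubstituted C8=C9 bond with a methyl on C8 and the (Z)-5-hydroxy-3-methylpent-3-enyl chain on C9. The four stereocentres C10, C5, C6 and C7 (all S) are contiguous; the C6 oxygen is syn-axial to the C10 and 4β methyl groups and trans-diaxial to the C7 oxygen. Fragile groups are the two allylic alcohols (C7 ionisable, C15 primary), the Z-trisubstituted C13=C14 bond, and an acetate next to a free hydroxyl (migration is blocked only by the trans-diaxial geometry). The real difficulty is the quaternary C10 beside C5 in a trans relation, a contra-steric 6β-oxygen, and an acetate on the most hindered of three hydroxyls. The key step exploits the fact that ring B (C5–C10) repeats the substitution of 2,6-dimethyl-1,4-benzoquinone: oxygen on C6, an oxidised sp2 carbon at C9 para to it, methyls on C8 and C10, and unsubstituted C5 and C7. Ring B can therefore be bought intact and ring A added across C5=C10.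

## Logic of the disconnections

19 to 18: the O–Si bonds at C7–O and C15–O are cut. Both free hydroxyls appear only in the last step, so the acetate never meets a competing alcohol. The forward step must remove two silyl ethers without ionising the allylic C7–O bond or moving the acetate.

18 to 17: the acyl C–O bond at C6 is cut. In 17 the 6β-hydroxyl is the only free one, which turns the selectivity problem into a plain, if hindered, acylation.

17 to 12 and 16: the sp2–sp3 bond C9–C11 is cut. This separates a C14 bicyclic core from a C6 chain whose Z alkene is bought, and makes the route convergent. The forward step is a cross-coupling at a tetrasubstituted vinyl triflate next to a quaternary carbon.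

12 to 11: the C6–H bond is cut (back to a ketone). A C6 ketone lets the axial 6β-alcohol arise from hydride attack on the open α face. The forward step needs α-face delivery despite the neighbouring 7α-silyl ether.

11 to 9 (through 10): the C7–O bond is cut. The oxygen enters by oxidation of a C6 silyl enol ether and arrives already silylated and differentiated. The forward step needs attack on the enol ether and not on C8=C9, which the triflate on C9 secures.

9 to 7 to 5: the O–S bond at C9 and the O–Si bond at C6 are cut. Both come from one diketone by two regiochemically unambiguous enolisations (C6 toward C7, C9 toward C8). The demand is kinetic deprotonation at C7 before C8.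

5 to 4 to 3: the C5–H bond is re-formed (epimerisation) and four C–H bonds are cut (two C=C bonds). This leads back to the cis-fused enedione that a cycloaddition delivers. The demand is a thermodynamic preference for the trans ring fusion.

3 to 1 and 2: the bonds C1–C10 and C4–C5 are cut. Ring A and the quaternary C10 come from one cycloaddition onto a symmetric, commercial ring B; twelve of the twenty skeletal carbons and the C6 and C9 oxygens are in place afterwards. The forward step needs catalyst control of the face and regiocontrol (CH2 terminus to the methyl-bearing carbon).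

16 to 15 to 14 to 13: the C–B bond, two C–H bonds of the alkyne and the O–Si bond are cut, back to a commercial Z-enynol. The demand is hydroboration at the terminal vinyl carbon only.

## Other disconnections considered

Alternative 1: The first plan that comes to mind keeps the whole skeleton of (−)-sclareol and cuts only C–O and C–H bonds. Allylic transposition at C13 and dehydration at C8 would give (13Z)-labda-8,13-dien-15-ol A1, and allylic oxidation the C7 enone A2. The chosen plan is preferred for three reasons. A C7 ketone is the wrong handle: oxygenation at C6 from the open α face would give 6α, and axial hydride delivery at C7 would give 7β, so both centres would need inversion. Allylic oxidation of A1 has C7, C11, C12, C14 and C17 to choose from. The transposition favours the 13E isomer.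

Alternative 2: Cut C4–C5 and C9–C10 in a biomimetic bicyclisation. A chiral Brønsted-acid-assisted Lewis acid would fold the acyclic (2Z,6E,10E)-tetraenyl silyl ether A3 into the bicycle A4 with the trans ring fusion set directly. The chosen plan is preferred because termination at the C8 cation gives a mixture of Δ7, Δ8 and Δ8(17) alkenes, the C13=C14 bond can cyclise further, and ring B arrives with no oxygen, which returns the C6/C7 problem of Alternative 1 after the key step.

Alternative 3: Take ring B from (R)-carvone and build ring A on it, cutting C1–C10 and C2–C3 and adding the C20 and one C4 methyl. α′-Methylation and then α′-allylation anti to the isopropenyl group would give A5 with C10 relayed from the bought C5; ozonolysis, aldol closure, hydrogenation and geminal dimethylation with Me2TiCl2 would give enone A6. This sets the trans fusion kinetically, but it is longer to the bicycle and the oxygen sits on C9/C7 (after chain addition and oxidative transposition it converges on A2). It therefore inherits the wrong-handle problem, whereas the chosen dienophile delivers the C6 ketone directly.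

Key step: step 1

Remark 1: the (R)-oxazaborolidinium catalyst is written in step 1; its sense of induction is assigned from the α-C–H···O binding model, and if it proved opposite the (S)-catalyst would be used with no other change.
Remark 2: (Z)-3-methylpent-2-en-4-yn-1-ol (13) and 4-methylpenta-1,3-diene (2) are taken as commercial.

## Route

Step 1
Reactants: 1 2,6-dimethyl-1,4-benzoquinone; 2 4-methylpenta-1,3-diene (excess)
Product: 3 (4aR,8aS)-2,5,5,8a-tetramethyl-4a,5,8,8a-tetrahydronaphthalene-1,4-dione (cis-fused)
Conditions: (R)-diphenylprolinol-derived B-(o-tolyl)oxazaborolidine (20 mol%), HNTf2 (18 mol%), CH2Cl2, −78 to −20 °C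
Reagents that add atoms: none
Why: The triflimide-activated oxazaborolidine binds the unhindered C6 carbonyl of 1 (the one flanked by two C–H) at the lone pair syn to an α-C–H, which lowers the LUMO and makes the methyl-bearing β-carbon C10 the electrophilic terminus of the adjacent C5=C10 bond. The reaction is a chiral-oxazaborolidinium-catalysed quinone Diels–Alder reaction, concerted but strongly asynchronous: the unhindered CH2 terminus of 2 (largest HOMO coefficient) bonds first to C10 and the gem-dimethyl terminus closes late onto the enolate-like C5, with positive charge building at the tertiary allylic C4. Ring A is closed in the [4+2] mode (six-membered, bonds C1–C10 and C4–C5 formed suprafacially on both partners). C10 (S) is set by the catalyst, which shields one face of the bound enone; C5 arises cis to the C10 methyl by suprafacial addition and is corrected in step 3. Regioselectivity is secured twice, electronically by coordination at C6=O and sterically because the alternative would join the CMe2 terminus to the methyl-bearing carbon. Site selectivity is no issue because the two C=C bonds of 1 are related by its twofold axis, and endo/exo selectivity is irrelevant because neither diene terminus becomes a stereocentre. The weak point is the inside methyl of 2, which disfavours the s-cis conformer; an asynchronous polar transition state tolerates a twisted diene better than a synchronous one, and excess diene with a slight excess of oxazaborolidine over HNTf2 (no free acid, to avoid cationic oligomerisation of 2) is planned.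

Step 2
Reactants: 3
Product: 4 (4aR,8aS)-2,5,5,8a-tetramethyloctahydronaphthalene-1,4-dione (cis-fused, mixture of C2 epimers)
Conditions: H2 (1 atm), Pd/C, EtOAc, rt
Reagents that add atoms: none
Why: Catalytic hydrogenation saturates both the cis-disubstituted ring A alkene and the electron-poor enedione alkene; ketones are not reduced under these conditions. The C8 configuration is immaterial because C8 becomes sp2 in step 5.

Step 3
Reactants: 4
Product: 5 (2R,4aS,8aS)-2,5,5,8a-tetramethyloctahydronaphthalene-1,4-dione (trans-fused, 8-methyl equatorial)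
Conditions: NaOMe (0.2 equiv), MeOH, rt; separation, cis fraction re-submitted
Reagents that add atoms: none
Why: Base-catalysed enolisation of the C6 ketone toward C5 equilibrates the ring fusion (and C8) under thermodynamic control, the classical epimerisation of angular-methyl quinone adducts. Trans-fused 5 is expected to be favoured because both chair forms of the cis isomer either keep the 1,3-diaxial methyl pair and add an axial ring carbon, or place the gem-dimethyl-bearing carbon axial on ring B. Ring B is saturated first so that it can adopt the chair on which this preference rests; C10 is quaternary and cannot epimerise.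

Step 4
Reactants: 5
Product: 7 (2R,4aS,8aS)-4-[(tert-butyldimethylsilyl)oxy]-2,5,5,8a-tetramethyl-4a,5,6,7,8,8a-hexahydronaphthalen-1(2H)-one, via potassium C6 enolate 6 (not isolated)
Conditions: KN(SiMe3)2 (1.05 equiv), THF, −78 °C; then TBSOTf
Reagents that add atoms: tert-butyldimethylsilyl trifluoromethanesulfonate, CC(C)(C)[Si](C)(C)OS(=O)(=O)C(F)(F)F
Why: Kinetic deprotonation by the bulky amide occurs at the only unhindered α-methylene, C7 (C5–H lies between two quaternary carbons, C8–H is a methine beside the more hindered carbonyl), and O-silylation gives the C6=C7 silyl enol ether. This masks the C6 ketone and differentiates the two carbonyls; C5 is not enolised and keeps its configuration.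

Step 5
Reactants: 7
Product: 9 (4aS,8aS)-4-[(tert-butyldimethylsilyl)oxy]-2,5,5,8a-tetramethyl-4a,5,6,7,8,8a-hexahydronaphthalen-1-yl trifluoromethanesulfonate, via potassium dienolate 8 (not isolated)
Conditions: KN(SiMe3)2 (1.1 equiv), THF, −78 °C; then PhNTf2, −78 to 0 °C
Reagents that add atoms: N-phenylbis(trifluoromethanesulfonimide), O=S(=O)(N(c1ccccc1)S(=O)(=O)C(F)(F)F)C(F)(F)F
Why: The C9 ketone can enolise only toward C8 because C10 is quaternary; O-triflation of the extended enolate fixes the future C8=C9 bond and provides the handle for the side chain. Enol triflate formation from a ketone flanked by a quaternary carbon and a methyl-bearing methine is standard.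

Step 6
Reactants: 9
Product: 11 (3S,4aS,8aS)-3-[(tert-butyldimethylsilyl)oxy]-2,5,5,8a-tetramethyl-4-oxo-3,4,4a,5,6,7,8,8a-octahydronaphthalen-1-yl trifluoromethanesulfonate, via silyloxy epoxide 10 (not isolated)
Conditions: mCPBA (1.05 equiv), NaHCO3, CH2Cl2, −20 to 0 °C
Reagents that add atoms: 3-chloroperoxybenzoic acid, OOC(=O)c1cccc(Cl)c1
Why: Rubottom oxidation: the electron-rich C6=C7 silyl enol ether is epoxidised in preference to the triflate-deactivated C8=C9 bond, from the α face because the β face of C6 is screened by the syn-axial C10 and 4β methyl groups. The silyloxy epoxide opens to the C6 oxocarbenium ion and 1,4-silyl migration delivers the 7α-silyl ether, so C7 (S) arrives already protected and differentiated from the later C6 hydroxyl.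

Step 7
Reactants: 11
Product: 12 (3S,4S,4aS,8aS)-3-[(tert-butyldimethylsilyl)oxy]-4-hydroxy-2,5,5,8a-tetramethyl-3,4,4a,5,6,7,8,8a-octahydronaphthalen-1-yl trifluoromethanesulfonate
Conditions: NaBH4, CeCl3·7H2O, MeOH/THF, −40 °C
Reagents that add atoms: none
Why: Luche-type 1,2-reduction: hydride should approach C6 from the α face because the β face is blocked by the two syn-axial methyl groups, giving the axial 6β-alcohol (6S) trans-diaxial to the 7α-silyl ether. The trans-diaxial relation also prevents 1,2-silyl migration, and CeCl3 keeps the medium non-basic so that C5 and C7 are not enolised.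

Step 8
Reactants: 13 (2Z)-3-methylpent-2-en-4-yn-1-ol
Product: 14 tert-butyldimethyl{[(2Z)-3-methylpent-2-en-4-yn-1-yl]oxy}silane
Conditions: TBSCl, imidazole, DMF, 0 °C to rt
Reagents that add atoms: tert-butyldimethylsilyl chloride, CC(C)(C)[Si](C)(C)Cl
Why: Standard silylation of the primary allylic alcohol; the Z geometry of the future C13=C14 bond is bought with 13.

Step 9
Reactants: 14
Product: 15 tert-butyldimethyl{[(2Z)-3-methylpenta-2,4-dien-1-yl]oxy}silane
Conditions: H2 (1 atm), lead-poisoned Pd/CaCO3, quinoline, hexane, rt
Reagents that add atoms: none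
Why: Semi-hydrogenation of the terminal alkyne on poisoned palladium stops at the 1,3-diene; the trisubstituted Z alkene is not touched.

Step 10
Reactants: 15; 12
Product: 17 (1S,2S,4aS,8aS)-2-[(tert-butyldimethylsilyl)oxy]-4-[(3Z)-5-[(tert-butyldimethylsilyl)oxy]-3-methylpent-3-en-1-yl]-3,4a,8,8-tetramethyl-1,2,4a,5,6,7,8,8a-octahydronaphthalen-1-ol, via alkyl-9-BBN borane 16 (not isolated)
Conditions: 15, 9-BBN, THF, 0 °C to rt; then 12, Pd(dppf)Cl2 (10 mol%), Cs2CO3, DMF/THF/H2O, 40 °C
Reagents that add atoms: none
Why: 9-BBN adds to the monosubstituted vinyl terminus of the diene with boron on the terminal carbon, and B-alkyl Suzuki–Miyaura coupling with the vinyl triflate forms the sp2–sp3 bond C9–C11 with retention of both alkene geometries. The hindered free 6β-hydroxyl and the silyl ethers tolerate the aqueous carbonate.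

Step 11
Reactants: 17
Product: 18 (1S,2S,4aS,8aS)-2-[(tert-butyldimethylsilyl)oxy]-4-[(3Z)-5-[(tert-butyldimethylsilyl)oxy]-3-methylpent-3-en-1-yl]-3,4a,8,8-tetramethyl-1,2,4a,5,6,7,8,8a-octahydronaphthalen-1-yl acetate
Conditions: Ac2O, DMAP, pyridine, 40 °C
Reagents that add atoms: acetic anhydride, CC(=O)OC(C)=O
Why: DMAP-catalysed acylation of the only free hydroxyl places the acetate on the most hindered oxygen without a selectivity problem.

Step 12
Reactants: 18
Product: 19 (13Z)-6β-acetoxylabda-8,13-diene-7α,15-diol, i.e. (1S,2S,4aS,8aS)-2-hydroxy-4-[(3Z)-5-hydroxy-3-methylpent-3-en-1-yl]-3,4a,8,8-tetramethyl-1,2,4a,5,6,7,8,8a-octahydronaphthalen-1-yl acetate (target)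
Conditions: HF·pyridine, pyridine, THF, 0 °C to rt
Reagents that add atoms: none
Why: Fluoride cleaves both silyl ethers; the pyridine-buffered reagent avoids ionisation of the allylic C7–O bond, and the trans-diaxial geometry prevents 6-to-7 acetyl migration.

## Compound list

1 | 2,6-dimethyl-1,4-benzoquinone | CC1=CC(=O)C=C(C)C1=O | starting material
2 | 4-methylpenta-1,3-diene | CC(C)=CC=C | starting material
3 | (4aR,8aS)-2,5,5,8a-tetramethyl-4a,5,8,8a-tetrahydronaphthalene-1,4-dione | O=C1C=C(C)C(=O)[C@@]2(C)CC=CC(C)(C)[C@@H]12 | intermediate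
4 | (4aR,8aS)-2,5,5,8a-tetramethyloctahydronaphthalene-1,4-dione (C2 epimers) | O=C1CC(C)C(=O)[C@@]2(C)CCCC(C)(C)[C@@H]12 | intermediate
5 | (2R,4aS,8aS)-2,5,5,8a-tetramethyloctahydronaphthalene-1,4-dione | O=C1C[C@@H](C)C(=O)[C@@]2(C)CCCC(C)(C)[C@H]12 | intermediate
6 | potassium (2R,4aS,8aS)-2,5,5,8a-tetramethyl-1-oxo-1,2,4a,5,6,7,8,8a-octahydronaphthalen-4-olate | [K+].[O-]C1=C[C@@H](C)C(=O)[C@@]2(C)CCCC(C)(C)[C@H]12 | intermediate (not isolated)
7 | (2R,4aS,8aS)-4-[(tert-butyldimethylsilyl)oxy]-2,5,5,8a-tetramethyl-4a,5,6,7,8,8a-hexahydronaphthalen-1(2H)-one | CC(C)(C)[Si](C)(C)OC1=C[C@@H](C)C(=O)[C@@]2(C)CCCC(C)(C)[C@H]12 | intermediate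
8 | potassium (4aS,8aS)-4-[(tert-butyldimethylsilyl)oxy]-2,5,5,8a-tetramethyl-4a,5,6,7,8,8a-hexahydronaphthalen-1-olate | [K+].CC(C)(C)[Si](C)(C)OC1=CC(C)=C([O-])[C@@]2(C)CCCC(C)(C)[C@H]12 | intermediate (not isolated)
9 | (4aS,8aS)-4-[(tert-butyldimethylsilyl)oxy]-2,5,5,8a-tetramethyl-4a,5,6,7,8,8a-hexahydronaphthalen-1-yl trifluoromethanesulfonate | CC(C)(C)[Si](C)(C)OC1=CC(C)=C(OS(=O)(=O)C(F)(F)F)[C@@]2(C)CCCC(C)(C)[C@H]12 | intermediate
10 | (3S,4S,4aS,8aS)-4-[(tert-butyldimethylsilyl)oxy]-3,4-epoxy-2,5,5,8a-tetramethyl-3,4,4a,5,6,7,8,8a-octahydronaphthalen-1-yl trifluoromethanesulfonate (6α,7α-epoxide) | CC(C)(C)[Si](C)(C)O[C@]12O[C@H]1C(C)=C(OS(=O)(=O)C(F)(F)F)[C@@]3(C)CCCC(C)(C)[C@H]23 | intermediate (not isolated)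
11 | (3S,4aS,8aS)-3-[(tert-butyldimethylsilyl)oxy]-2,5,5,8a-tetramethyl-4-oxo-3,4,4a,5,6,7,8,8a-octahydronaphthalen-1-yl trifluoromethanesulfonate | O=C1[C@@H](O[Si](C)(C)C(C)(C)C)C(C)=C(OS(=O)(=O)C(F)(F)F)[C@@]2(C)CCCC(C)(C)[C@H]12 | intermediate
12 | (3S,4S,4aS,8aS)-3-[(tert-butyldimethylsilyl)oxy]-4-hydroxy-2,5,5,8a-tetramethyl-3,4,4a,5,6,7,8,8a-octahydronaphthalen-1-yl trifluoromethanesulfonate | O[C@@H]1[C@@H](O[Si](C)(C)C(C)(C)C)C(C)=C(OS(=O)(=O)C(F)(F)F)[C@@]2(C)CCCC(C)(C)[C@H]12 | intermediate
13 | (2Z)-3-methylpent-2-en-4-yn-1-ol | OC/C=C(/C)C#C | starting material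
14 | tert-butyldimethyl{[(2Z)-3-methylpent-2-en-4-yn-1-yl]oxy}silane | CC(C)(C)[Si](C)(C)OC/C=C(/C)C#C | intermediate
15 | tert-butyldimethyl{[(2Z)-3-methylpenta-2,4-dien-1-yl]oxy}silane | CC(C)(C)[Si](C)(C)OC/C=C(/C)C=C | intermediate
16 | 9-{(3Z)-5-[(tert-butyldimethylsilyl)oxy]-3-methylpent-3-en-1-yl}-9-borabicyclo[3.3.1]nonane | CC(C)(C)[Si](C)(C)OC/C=C(/C)CCB1C2CCCC1CCC2 | intermediate (not isolated)
17 | (1S,2S,4aS,8aS)-2-[(tert-butyldimethylsilyl)oxy]-4-[(3Z)-5-[(tert-butyldimethylsilyl)oxy]-3-methylpent-3-en-1-yl]-3,4a,8,8-tetramethyl-1,2,4a,5,6,7,8,8a-octahydronaphthalen-1-ol | O[C@@H]1[C@@H](O[Si](C)(C)C(C)(C)C)C(C)=C(CC/C(C)=C\CO[Si](C)(C)C(C)(C)C)[C@@]2(C)CCCC(C)(C)[C@H]12 | intermediate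
18 | (1S,2S,4aS,8aS)-2-[(tert-butyldimethylsilyl)oxy]-4-[(3Z)-5-[(tert-butyldimethylsilyl)oxy]-3-methylpent-3-en-1-yl]-3,4a,8,8-tetramethyl-1,2,4a,5,6,7,8,8a-octahydronaphthalen-1-yl acetate | CC(=O)O[C@@H]1[C@@H](O[Si](C)(C)C(C)(C)C)C(C)=C(CC/C(C)=C\CO[Si](C)(C)C(C)(C)C)[C@@]2(C)CCCC(C)(C)[C@H]12 | intermediate
19 | (1S,2S,4aS,8aS)-2-hydroxy-4-[(3Z)-5-hydroxy-3-methylpent-3-en-1-yl]-3,4a,8,8-tetramethyl-1,2,4a,5,6,7,8,8a-octahydronaphthalen-1-yl acetate | CC(=O)O[C@@H]1[C@@H](O)C(C)=C(CC/C(C)=C\CO)[C@@]2(C)CCCC(C)(C)[C@H]12 | target

## Step count and least certain steps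

Total: 12 steps. Longest linear sequence: 10 steps (steps 1–7, 10, 11, 12 from 1).

Step 1 (key step). The most likely failure is a sluggish cycloaddition: the inside methyl of 2 disfavours the s-cis conformer, and the strong Lewis acid may instead trigger cationic oligomerisation of the diene or let an unselective background reaction erode the enantioselectivity. The fallback sets out from 1 and returns at 4. Diene 2 is replaced by allylidenecyclopropane F1, made by Wittig reaction of cyclopropyltriphenylphosphonium bromide (KOt-Bu) with acrolein; it has no inside substituent and serves as an equivalent of a 1,1-dimethyl diene. Cycloaddition with 1 under the same catalyst should give the spiro adduct F2. Diimide (potassium azodicarboxylate, AcOH) saturates the ring A alkene without opening the three-membered ring, and Zn/AcOH reduces the enedione to the spiro dione F3. Hydrogenolysis of the distal cyclopropane bond (H2, PtO2, AcOH, with re-oxidation of any carbinol by a periodinane oxidant) then unveils the gem-dimethyl group of 4.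

Step 3. The risk is an equilibrium that leaves a large share of the cis-fused isomer, because the trans isomer carries the 1,3-diaxial methyl pair and the preference rests on a conformational estimate only.

Step 6. The risk is loss of regiochemical or chemical control in the oxidation: hydrolysis of the silyl enol ether without oxygen transfer, or incomplete silyl migration. The fallback sets out from 9 and returns at 11. The silyl enol ether is cleaved selectively (HF·pyridine, THF, −20 °C) to the β,γ-unsaturated ketone F4. Its potassium dienolate (KN(SiMe3)2, −78 °C) is hydroxylated at the α-carbon C7 from the α face with 3-phenyl-2-(phenylsulfonyl)oxaziridine to give hydroxy ketone F5. Silylation (TBSOTf, 2,6-lutidine) gives 11.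

Step 7. The risk is poor facial selectivity, because the 7α-silyl ether hinders the α face and, on stereoelectronic grounds, favours attack anti to the C7–O bond, which would give the 6α-alcohol. The fallback sets out from 11 and returns at 12. The silyl group is removed (HF·pyridine) to give hydroxy ketone F5. Me4NBH(OAc)3 (MeCN/AcOH, −20 °C) binds the 7α-hydroxyl and delivers hydride intramolecularly to the α face of C6, giving the trans-diol F6. The less hindered allylic 7-hydroxyl is then silylated selectively (TBSOTf, 2,6-lutidine, −78 °C).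

Step 10. The risk is a slow coupling at the tetrasubstituted, neopentylic triflate, with β-hydride elimination from the alkylpalladium intermediate or imperfect regioselectivity in the diene hydroboration. The fallback sets out from 12 and returns at 17; it forms C12–C13 instead of C9–C11. Stille coupling of 12 with tributyl(vinyl)stannane (Pd(PPh3)4, LiCl, THF, 65 °C) gives the 9-vinyl diene F7. Its terminal vinyl group is hydroborated with excess 9-BBN and the borane is coupled (Pd(dppf)Cl2, Cs2CO3) with the vinyl iodide F8. F8 is made from but-2-yn-1-ol by trans-hydroalumination and iodination (NaAlH2(OCH2CH2OMe)2, then I2) followed by silylation.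

## Further compounds

F1 | step 1 | allylidenecyclopropane (prop-2-en-1-ylidenecyclopropane) | C=CC=C1CC1
F2 | step 1 | (4a'R,8a'S)-2',8a'-dimethyl-4a',8a'-dihydro-8'H-spiro[cyclopropane-1,5'-naphthalene]-1',4'-dione | O=C1C=C(C)C(=O)[C@@]2(C)CC=CC3(CC3)[C@@H]12
F3 | step 1 | (4a'R,8a'S)-2',8a'-dimethylhexahydro-1'H-spiro[cyclopropane-1,5'-naphthalene]-1',4'(4a'H)-dione (C2' epimers) | O=C1CC(C)C(=O)[C@@]2(C)CCCC3(CC3)[C@@H]12
F4 | step 6 | (4aS,8aS)-2,5,5,8a-tetramethyl-4-oxo-3,4,4a,5,6,7,8,8a-octahydronaphthalen-1-yl trifluoromethanesulfonate | O=C1CC(C)=C(OS(=O)(=O)C(F)(F)F)[C@@]2(C)CCCC(C)(C)[C@H]12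
F5 | step 6 | (3S,4aS,8aS)-3-hydroxy-2,5,5,8a-tetramethyl-4-oxo-3,4,4a,5,6,7,8,8a-octahydronaphthalen-1-yl trifluoromethanesulfonate | O=C1[C@@H](O)C(C)=C(OS(=O)(=O)C(F)(F)F)[C@@]2(C)CCCC(C)(C)[C@H]12
F6 | step 7 | (3S,4S,4aS,8aS)-3,4-dihydroxy-2,5,5,8a-tetramethyl-3,4,4a,5,6,7,8,8a-octahydronaphthalen-1-yl trifluoromethanesulfonate | O[C@@H]1[C@@H](O)C(C)=C(OS(=O)(=O)C(F)(F)F)[C@@]2(C)CCCC(C)(C)[C@H]12
F7 | step 10 | (1S,2S,4aS,8aS)-2-[(tert-butyldimethylsilyl)oxy]-4-ethenyl-3,4a,8,8-tetramethyl-1,2,4a,5,6,7,8,8a-octahydronaphthalen-1-ol | O[C@@H]1[C@@H](O[Si](C)(C)C(C)(C)C)C(C)=C(C=C)[C@@]2(C)CCCC(C)(C)[C@H]12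
F8 | step 10 | tert-butyl{[(2Z)-3-iodobut-2-en-1-yl]oxy}dimethylsilane | CC(C)(C)[Si](C)(C)OC/C=C(/C)I
A1 | alternative 1 | (2Z)-3-methyl-5-[(4aS,8aS)-2,5,5,8a-tetramethyl-3,4,4a,5,6,7,8,8a-octahydronaphthalen-1-yl]pent-2-en-1-ol ((13Z)-labda-8,13-dien-15-ol) | CC1=C(CC/C(C)=C\CO)[C@@]2(C)CCCC(C)(C)[C@@H]2CC1
A2 | alternative 1 | (4aS,8aS)-4-[(3Z)-5-hydroxy-3-methylpent-3-en-1-yl]-3,4a,8,8-tetramethyl-4a,5,6,7,8,8a-hexahydronaphthalen-2(1H)-one | C1C(=O)C(C)=C(CC/C(C)=C\CO)[C@@]2(C)CCCC(C)(C)[C@H]12
A3 | alternative 2 | tert-butyldimethyl{[(2Z,6E,10E)-3,7,11,15-tetramethylhexadeca-2,6,10,14-tetraen-1-yl]oxy}silane | CC(C)=CCC/C(C)=C/CC/C(C)=C/CC/C(C)=C\CO[Si](C)(C)C(C)(C)C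
A4 | alternative 2 | tert-butyldimethyl{[(2Z)-3-methyl-5-[(4aS,8aS)-2,5,5,8a-tetramethyl-3,4,4a,5,6,7,8,8a-octahydronaphthalen-1-yl]pent-2-en-1-yl]oxy}silane | CC1=C(CC/C(C)=C\CO[Si](C)(C)C(C)(C)C)[C@@]2(C)CCCC(C)(C)[C@@H]2CC1
A5 | alternative 3 | (5S,6S)-2,6-dimethyl-5-(prop-1-en-2-yl)-6-(prop-2-en-1-yl)cyclohex-2-en-1-one | C1C=C(C)C(=O)[C@@](C)(CC=C)[C@@H]1C(C)=C
A6 | alternative 3 | (4aS,8aS)-2,5,5,8a-tetramethyl-4a,5,6,7,8,8a-hexahydronaphthalen-1(4H)-one | C1C=C(C)C(=O)[C@@]2(C)CCCC(C)(C)[C@H]12
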